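0.671 h is the working life of the autumn flask, the plateau of target divided by its starting rate. You know this quantity as the time constant of a step response: here the gap between c_target and the plateau is taken to shrink as exp(−t/τ).

| flask | starting material | free catalyst | time |
|---|---|---|---|
| autumn | 0.250 M | 0.0130 M |  |
| dusk | 0.250 M | 0.0190 M |  |
| noon | 0.120 M | 0.0130 M |  |
| dawn | 0.250 M | 0.0130 M | 7.5 h |

| run | time / h | [target] / M |
|---|---|---|
| autumn run | 0.23 | 0.0196 |
| autumn run | 0.69 | 0.0438 |
| autumn run | 1.3 | 0.0594 |
| autumn run | 2.1 | 0.0637 |
| autumn run | 3.0 | 0.0675 |
| dusk run | 0.23 | 0.0277 |
| dusk run | 0.69 | 0.0566 |
| dusk run | 1.3 | 0.0736 |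
| dusk run | 2.1 | 0.0801 |
| dusk run | 3.0 | 0.0835 |
| noon run | 0.23 | 0.0097 |
| noon run | 0.69 | 0.0203 |
| noon run | 1.3 | 0.0284 |
| noon run | 2.1 | 0.0320 |
| noon run | 3.0 | 0.0297 |

(standard deviation of a reading: 0.002 M)

* order of the initial rate in [free catalyst], near the charge of the autumn run, the rate being that where two percent of its starting material are target
* order of the initial rate in [starting material], near the charge of the autumn run, the rate being that where two percent of its starting material are target (one fixed amount of target, the same in the runs compared)
* target in the dawn run at 7.5 h, as a share of the starting material charged

- Overall: starting material -> target, with free catalyst as catalyst.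
- Constant volume, constant temperature.
- An order is taken over about fifteen percent of the charge, up and down.

I read the autumn value from two readings, the last as plateau and the first as a point on the rise. That puts the autumn starting rate at 0.101 M h⁻¹. The same reckoning on the dusk run gives a life of 0.571 h and a rate of 0.146 M h⁻¹.

The order is the log-slope of rate against concentration. Taken from the raw first readings of dusk and autumn, the order in free catalyst is 0.911. That reading leans low, because the dusk life as read is shorter, so the dusk rate has sagged further by then. Through the starting rates the order becomes 0.986. The first readings of noon and autumn give 0.958 in starting material, coarsely, since each rests on single readings.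

Now bracket the dawn run, which repeats the autumn charge. From below stands the last autumn reading, 27.0 % of the charge, good to 0.800 %. From above, let the rate of the last autumn stretch, 0.00422 M h⁻¹, run unchanged to 7.5 h, which gives 34.6 %. The rate read has been falling from stretch to stretch, so let it die away with τ instead; the tail then adds rate times τ, and the ceiling, now an estimate resting on that assumption and on two scattered readings, drops to 28.1 %.

The forecast, holding that dawn “should sit on the plateau”, gives 27.3 %, inside my bracket, with 1 in starting material and 0.88 in free catalyst, lower than my order.

The dawn flask gives 27.8 %, with orders 1.0 in free catalyst and 1.1 in starting material.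

    free catalyst + starting material → target + free catalyst (32.04 M⁻¹ h⁻¹)
    starting material → decomposed substrate (0.7416 h⁻¹)
    2 free catalyst → 2 spent catalyst (23.04 M⁻¹ h⁻¹)

The autumn rate where two percent has turned is 0.095 M h⁻¹, and the dawn target divided by it gives a life of 0.729 h, against the 0.671 h read from the autumn readings. The dusk run, at 0.14 M h⁻¹ at that same amount of target, gives from its last reading a life of 0.591 h.

The readings are simulated with constants of no real substance.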